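## The problem

The target 26 is a flavonol, 2-(3,5-dihydroxy-4-methoxyphenyl)-3,5-dihydroxy-7,8-dimethoxy-4H-chromen-4-one. Ring A is fused to the pyranone ring C through C4a–C8a, and ring B is attached at C2. There is no stereocenter, so nothing has to be controlled in space. The whole task is to place eight oxygen functions correctly: the 4-oxo group, four free hydroxyls (C3, C5, C3', C5') and three methyl ethers (C7, C8, C4'). Each methyl ether lies beside or between free hydroxyls, so a late unselective methylation or demethylation is excluded and the hydroxyls must travel under groups that leave cleanly. Ring A carries the 5,7,8-trioxygenation with C6 free; the C8 oxygen is para to the C5 hydroxyl, so the ring is a masked quinol and is easily over-oxidised. The 3-hydroxychromone of ring C is cleaved by alkaline oxidants, and a free 5,8-quinol is air-sensitive in base, so the closing steps must be mild and the last deprotection neutral. The feature that opens the structure to a convergent key step is on ring A: O1 on C8a and the acyl carbon C4 on C4a are ortho neighbours, and the C5 oxygen sits on the other side of C4a. That is the pattern left when an oxygen nucleophile and an acyl group add across the triple bond of a 3-alkoxyaryne, with the alkoxy group deciding which end receives which.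

## Retrosynthesis

**26 from 25.** The last cut is at the three O–benzyl bonds (O3, O3', O5'). One hydrogenolysis under neutral conditions frees all three hydroxyls of 25 and leaves the methyl ethers and the chelated 5-OH alone. This is preferred to any endgame by selective demethylation, because the 4'-OMe flanked by two hydroxyls and the 7,8-dimethoxy pair would not survive a Lewis acid reliably.

**25 from 24 from 22.** The O8–methyl bond and then the C8–O bond are cut. In quinol 24 the 8-OH is an ordinary phenol and the 5-OH is locked in a hydrogen bond to C4=O, so one equivalent of methylating agent should find O8 only. The C8 oxygen itself comes from Elbs persulfate oxidation of the 5-hydroxyflavone 22, through the aryl sulfate 23. C8 is the only position para to the 5-oxygen, and the 3-benzyloxy group keeps ring C out of the alkaline oxidation. Carrying the C8 oxygen through the key step instead would put alkoxy groups on both sides of the aryne triple bond and cancel its regiochemical bias; that is why this oxygen is paid for late.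

**22 from 21 from 18.** The O3–benzyl bond and the C3–O bond are cut. The C3 oxygen is introduced by epoxidation of the C2=C3 bond of flavone 18 with dimethyldioxirane (epoxide 19), acid isomerisation to the 3-hydroxyflavone 20, and loss of the MOM group under the same acid to give 21. The step is placed before the C8 oxidation on purpose: 18 has no free phenol and the least electron-rich ring A of the whole sequence, so the dioxirane has only the enol-ether double bond to attack. Selective benzylation of the 3-OH of 21 is asked to rely on the weaker chelation of O3–H compared with O5–H.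

**18 from 8 and 15.** This is the central cut: O1–C8a, C4–C4a and O1–C2 are broken together, which removes ring C and divides the molecule into the silyl triflate 8 and the arylpropiolic acid 15, two fragments of similar size. Condensation routes that start from a preformed 2-hydroxyaryl ketone form only one of these bonds per step and need a differentially protected acylphloroglucinol. In the forward direction fluoride must release aryne 16, the carboxylate oxygen must add to the carbon remote from the OMOM group, the acyl group must migrate to the carbon next to it (ynone 17), and the phenoxide must close ring C in the 6-endo mode. MOM is chosen for O5 because it polarises the aryne, survives fluoride at high temperature and leaves with mild acid. Benzyl is chosen for ring B because it survives fluoride, acid, alkali and persulfate.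

**8 from 6, 3, 2 and 1.** The O–triflyl bond, the C–Si bond and the two O-protecting groups are cut. The silicon is placed by directed ortho-metalation of carbamate 3 at the position between the carbamate and the OMOM group (via 4 and 5), and the carbamate of 6 is exchanged for triflate in one flask (via phenol 7). Carbamate 3 comes from the mono-MOM ether 2 of 5-methoxyresorcinol 1. The three oxygens of 1 become O1-side triflate, O5 and O7 of the flavone.

**15 from 13, 12, 11, 10 and 9.** The C–CO2H bond and the alkyne are cut back to aldehyde 12 by the Corey–Fuchs sequence (dibromoalkene 13, acetylide 14, CO2). Aldehyde 12 is reached from 3,5-dihydroxy-4-methoxybenzoic acid 9 by exhaustive benzylation (10), reduction (11) and oxidation. The 4'-methyl ether and the symmetry of ring B are bought with the starting material.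

## Roads not taken

Alternative 1: The cut is through C2–C3 and the C4 carbonyl oxygen, with ring C masked as an isoxazole. In the forward step the hydroximoyl chloride A1, dehydrochlorinated by KHCO3, adds as a 1,3-dipole to the ring A alkynylboronate A2 and gives the isoxazole-4-boronate A3. Oxidation of the C–B bond, reductive N–O cleavage, debenzylation and cyclodehydration (O1–C2) would then give the flavonol. Its merit is real: every oxygen of ring A, the C8 methoxy included, and the C3 oxygen are in place from the start, so it needs neither a persulfate oxidation nor a dioxirane, and alkynylboronate cycloadditions are regiochemically dependable. Its weak points for this target are three. A2 is a pentasubstituted benzene with two ortho substituents beside the alkyne, which needs a multistep synthesis of its own and should slow the cycloaddition enough for dipole dimerisation to compete. The unmasked 2-hydroxy-1,3-dicarbonyl stage is prone to oxidative and retro-Claisen cleavage. The 5-oxygen arrives as a methyl ether and must be cleaved at the end beside the 7-, 8- and 4'-methyl ethers, the last flanked by two hydroxyls. Alternative 1 is better in oxidation economy on ring A. The chosen plan sets against that shorter fragment syntheses, a key step that gives the flavone nucleus in one operation on a known substrate class, and protecting groups that leave without a selective demethylation.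

Alternative 2: The cut is O1–C8a, made by umpolung of ring A. The diketone A4 (a 2-benzyloxy-1,3-diketone on a 2-hydroxy-4,5-dimethoxyphenyl ring) would be oxidised at a graphite anode in methanol with LiClO4 to the quinone monoketal A5. The enol oxygen adds to C8a of A5 and loss of methanol restores ring A, giving A6, which is the same compound as 25 of the present route. This is the shortest road: A4 should be available in a few steps from a commercial trioxygenated acetophenone by acylation and base-induced acyl transfer, the C7 and C8 methoxy groups and the C3 oxygen are built in, and one hydrogenolysis finishes the synthesis. If the key step worked, it would roughly halve the step count, and in that respect it is clearly superior. Its weakness is that the ring closure has no close precedent. The acyl-deactivated, hydrogen-bonded phenol must be oxidised selectively beside an electron-rich trialkoxyaryl ring and an enolisable α-alkoxy diketone. Methanol competes with the enol oxygen for C8a, and the central carbon of the diketone could attack in its place. The chosen plan answers with a key step of a known type whose regiochemistry can be predicted from the substrate, and its uncertain steps are classical, if modest-yielding, ring A oxidations.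

Alternative 3: The cut is C4a–C8a, building ring A from an acyclic chain, followed by O1–C2. Mg(OMe)2 in methanol would open the 4-pyranone A7 to the tetraoxo ester A8, whose C4a methylene acylates the ester carbon in a Claisen closure; aqueous acid then closes ring C and gives the 5,7-dihydroxyflavone A9. The key step is mild and needs no sealed tube at 125 °C, which is an advantage over the chosen plan. For this target the gain is small. A9 carries only the plain 5,7-dihydroxy pattern, so 7-O-methylation, C8 oxidation, 8-O-methylation and C3 oxidation would all still follow; that is the whole late stage of the chosen plan plus one step. A7 must be assembled in several steps, and aldol folding of A8 competes with the Claisen mode. The same flavone type is also reachable by classical condensation chemistry from aromatic starting materials in fewer steps, so building ring A from a chain buys nothing here. The chosen plan arrives at its key-step product with the 7-methoxy group in place and the 5-oxygen already differentiated.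

Key step: step 10

Remark on the chemistry: the target is achiral; the only stereogenic intermediate, epoxide 19, forms as a racemate and loses both stereocenters in the same step. Compounds 1 and 9 are taken as purchasable.

## Route

Step 1
Reactants: 1 5-methoxyresorcinol
Product: 2 3-methoxy-5-(methoxymethoxy)phenol
Conditions: MOMCl (0.9 equiv), iPr2NEt, THF, 0 °C to rt
Reagents that add atoms: chloromethyl methyl ether, COCCl
Why: Statistical mono-O-alkylation of a symmetrical diphenol; a deficit of MOMCl keeps the bis-ether low, and recovered 1 (and the bis-ether after acid hydrolysis) is recycled.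

Step 2
Reactants: 2 3-methoxy-5-(methoxymethoxy)phenol
Product: 3 3-methoxy-5-(methoxymethoxy)phenyl N-(propan-2-yl)carbamate
Conditions: iPrNCO, Et3N (cat.), CH2Cl2, rt
Reagents that add atoms: isopropyl isocyanate, CC(C)N=C=O
Why: Base-catalysed addition of the phenol to the isocyanate gives the secondary carbamate, a strong ortho-director that can later be removed by mild E1cB cleavage.

Step 3
Reactants: 3 3-methoxy-5-(methoxymethoxy)phenyl N-(propan-2-yl)carbamate
Product: 6 5-methoxy-3-(methoxymethoxy)-2-(trimethylsilyl)phenyl N-(propan-2-yl)carbamate, via N-silyl carbamate 4 (not isolated), via C-silylated N-silyl carbamate 5 (not isolated)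
Conditions: TBSOTf, TMEDA, Et2O, 0 °C to rt; n-BuLi, TMEDA, −78 °C; TMSCl, −78 °C to rt; cold aq. NaHSO4
Reagents that add atoms: chlorotrimethylsilane, C[Si](C)(C)Cl
Why: Directed ortho-metalation: N-silylation in the flask protects the carbamate N–H, n-BuLi then removes the proton flanked by the carbamate and the chelating OMOM group in preference to the one flanked by carbamate and OMe, TMSCl traps the aryllithium, and the N–Si bond is hydrolysed on work-up.

Step 4
Reactants: 6 5-methoxy-3-(methoxymethoxy)-2-(trimethylsilyl)phenyl N-(propan-2-yl)carbamate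
Product: 8 5-methoxy-3-(methoxymethoxy)-2-(trimethylsilyl)phenyl trifluoromethanesulfonate, via silyl phenol 7 (not isolated)
Conditions: DBU, Et2NH, MeCN, 40 °C; then PhNTf2, rt
Reagents that add atoms: N-phenylbis(trifluoromethanesulfonimide), O=S(=O)(N(c1ccccc1)S(=O)(=O)C(F)(F)F)C(F)(F)F
Why: One-flask decarbamoylation and triflation: DBU deprotonates the carbamate N–H, the phenoxide is expelled (E1cB) while Et2NH scavenges the isocyanate, and PhNTf2 triflates the phenoxide, so the acid-sensitive electron-rich silyl phenol is never handled.

Step 5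
Reactants: 9 3,5-dihydroxy-4-methoxybenzoic acid
Product: 10 benzyl 3,5-bis(benzyloxy)-4-methoxybenzoate
Conditions: BnBr (3.5 equiv), K2CO3, DMF, 60 °C
Reagents that add atoms: benzyl bromide, BrCc1ccccc1
Why: Williamson benzylation of both phenols, with the carboxylate esterified in the same operation.

Step 6
Reactants: 10 benzyl 3,5-bis(benzyloxy)-4-methoxybenzoate
Product: 11 [3,5-bis(benzyloxy)-4-methoxyphenyl]methanol
Conditions: LiAlH4, THF, 0 °C to rt
Reagents that add atoms: none
Why: Hydride reduction of the ester to the benzylic alcohol; aryl benzyl and methyl ethers are inert.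

Step 7
Reactants: 11 [3,5-bis(benzyloxy)-4-methoxyphenyl]methanol
Product: 12 3,5-bis(benzyloxy)-4-methoxybenzaldehyde
Conditions: MnO2 (activated, excess), CH2Cl2, rt
Reagents that add atoms: none
Why: MnO2 oxidises the electron-rich benzylic alcohol to the aldehyde and stops there.

Step 8
Reactants: 12 3,5-bis(benzyloxy)-4-methoxybenzaldehyde
Product: 13 1,3-bis(benzyloxy)-5-(2,2-dibromoethenyl)-2-methoxybenzene
Conditions: CBr4, PPh3, CH2Cl2, 0 °C
Reagents that add atoms: carbon tetrabromide, BrC(Br)(Br)Br
Why: First stage of the Corey–Fuchs reaction, a Wittig-type olefination by the dibromomethylene ylide.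

Step 9
Reactants: 13 1,3-bis(benzyloxy)-5-(2,2-dibromoethenyl)-2-methoxybenzene
Product: 15 3-[3,5-bis(benzyloxy)-4-methoxyphenyl]prop-2-ynoic acid, via lithium acetylide 14 (not isolated)
Conditions: n-BuLi (2.2 equiv), THF, −78 °C; CO2, −78 °C to rt; aq. HCl
Reagents that add atoms: carbon dioxide, O=C=O
Why: Second stage of the Corey–Fuchs reaction: bromine–lithium exchange and elimination give the lithium acetylide, which is carboxylated by CO2; at −78 °C the benzyl ethers are not deprotonated.

Step 10
Reactants: 8 5-methoxy-3-(methoxymethoxy)-2-(trimethylsilyl)phenyl trifluoromethanesulfonate; 15 3-[3,5-bis(benzyloxy)-4-methoxyphenyl]prop-2-ynoic acid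
Product: 18 2-[3,5-bis(benzyloxy)-4-methoxyphenyl]-7-methoxy-5-(methoxymethoxy)-4H-chromen-4-one, via aryne 16 (not isolated), via hydroxyaryl ynone 17 (not isolated)
Conditions: CsF (4 equiv), 8 (1.5 equiv), THF, 125 °C (sealed tube), 24 h
Reagents that add atoms: none
Why: CsF converts 15 into its caesium carboxylate and desilylates 8, and loss of triflate gives aryne 16. The carboxylate oxygen adds to the aryne carbon remote from the OMOM group (O1–C8a), because the inductively withdrawing alkoxy group beside the triple bond makes that carbon the electrophilic one and stabilises the carbanion formed next to itself; the other methoxy group is not adjacent to the triple bond and has little say. The aryl anion at C4a attacks the neighbouring ester carbonyl through a four-membered transition state, and collapse moves the alkynoyl group from oxygen to carbon (C4–C4a), giving the phenoxide of ynone 17. This phenoxide adds to the β-carbon of the ynone in a 6-endo-dig oxa-Michael closure (O1–C2) that forms ring C, and the vinyl anion is protonated by the hydrogen fluoride set free at the start. The closest known reaction type is the fluoride-mediated insertion of arynes into the C–O bond of carboxylic acids to give ortho-hydroxyaryl ketones, which with 3-arylpropiolic acids runs on to flavones. No stereocenter is formed. The step needs three selectivities: the site of oxygen addition, secured by the 3-alkoxy group; acyl transfer over protonation of the aryl anion, secured by the aprotic medium and the high temperature; and 6-endo over 5-exo closure, which is the usual course for a phenoxide on an aryl ynone under aprotic conditions, the aurone being the by-product to watch for.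

Step 11
Reactants: 18 2-[3,5-bis(benzyloxy)-4-methoxyphenyl]-7-methoxy-5-(methoxymethoxy)-4H-chromen-4-one
Product: 21 2-[3,5-bis(benzyloxy)-4-methoxyphenyl]-3,5-dihydroxy-7-methoxy-4H-chromen-4-one, via flavone 2,3-epoxide 19 (not isolated), via 3-hydroxy MOM ether 20 (not isolated)
Conditions: DMDO (acetone solution, excess), CH2Cl2, 0 °C to rt; evaporate; TsOH·H2O (cat.), CH2Cl2, rt; then MeOH, conc. HCl, 50 °C
Reagents that add atoms: dimethyldioxirane, CC1(C)OO1
Why: Dimethyldioxirane epoxidises the C2=C3 enol-ether bond of the flavone under neutral conditions; acid opens the racemic epoxide at C2 (cation stabilised by O1 and ring B) and loss of H3 gives the 3-hydroxyflavone, after which HCl in methanol removes the peri MOM group by acetal exchange; both stereocenters of 19 vanish when ring C re-aromatises.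

Step 12
Reactants: 21 2-[3,5-bis(benzyloxy)-4-methoxyphenyl]-3,5-dihydroxy-7-methoxy-4H-chromen-4-one
Product: 22 3-(benzyloxy)-2-[3,5-bis(benzyloxy)-4-methoxyphenyl]-5-hydroxy-7-methoxy-4H-chromen-4-one
Conditions: BnBr (1.1 equiv), K2CO3, DMF, rt
Reagents that add atoms: benzyl bromide, BrCc1ccccc1
Why: Regioselective Williamson benzylation: the 3-OH is more acidic and less firmly chelated than the 5-OH peri to C4=O, so one equivalent of BnBr alkylates O3 only, which also blocks the sensitive 3-hydroxychromone for the next step.

Step 13
Reactants: 22 3-(benzyloxy)-2-[3,5-bis(benzyloxy)-4-methoxyphenyl]-5-hydroxy-7-methoxy-4H-chromen-4-one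
Product: 24 3-(benzyloxy)-2-[3,5-bis(benzyloxy)-4-methoxyphenyl]-5,8-dihydroxy-7-methoxy-4H-chromen-4-one, via potassium 8-sulfate 23 (not isolated)
Conditions: K2S2O8, aq. KOH, pyridine, 15–20 °C, 24 h; then aq. HCl, Na2SO3, 70 °C
Reagents that add atoms: potassium peroxydisulfate, [K+].[K+].[O-]S(=O)(=O)OOS(=O)(=O)[O-]
Why: Elbs persulfate oxidation: the 5-phenoxide attacks the peroxide oxygen through its para carbon C8, the only free para position and one further activated by the 7-methoxy group, and the aryl sulfate is hydrolysed by acid to the quinol; the reaction is classical for 3-alkoxy-5-hydroxy-7-methoxyflavones.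

Step 14
Reactants: 24 3-(benzyloxy)-2-[3,5-bis(benzyloxy)-4-methoxyphenyl]-5,8-dihydroxy-7-methoxy-4H-chromen-4-one
Product: 25 3-(benzyloxy)-2-[3,5-bis(benzyloxy)-4-methoxyphenyl]-5-hydroxy-7,8-dimethoxy-4H-chromen-4-one
Conditions: Me2SO4 (1.05 equiv), K2CO3, acetone, reflux, under Ar
Reagents that add atoms: dimethyl sulfate, COS(=O)(=O)OC
Why: Selective O-methylation: the 8-OH is an ordinary phenol and the 5-OH is held in a hydrogen bond to C4=O, so one equivalent of Me2SO4 with K2CO3 methylates O8 only; argon protects the quinol from air oxidation in base.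

Step 15
Reactants: 25 3-(benzyloxy)-2-[3,5-bis(benzyloxy)-4-methoxyphenyl]-5-hydroxy-7,8-dimethoxy-4H-chromen-4-one
Product: 26 2-(3,5-dihydroxy-4-methoxyphenyl)-3,5-dihydroxy-7,8-dimethoxy-4H-chromen-4-one
Conditions: H2 (1 atm), Pd/C, EtOAc/MeOH, rt
Reagents that add atoms: none
Why: Catalytic hydrogenolysis removes the three benzyl ethers under neutral conditions; the methyl ethers and the flavonol C2=C3 bond are not touched at one atmosphere and room temperature.

## Compound list

1 | 5-methoxyresorcinol | COc1cc(O)cc(O)c1 | starting material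
2 | 3-methoxy-5-(methoxymethoxy)phenol | COCOc1cc(O)cc(OC)c1 | intermediate
3 | 3-methoxy-5-(methoxymethoxy)phenyl N-(propan-2-yl)carbamate | COCOc1cc(OC)cc(OC(=O)NC(C)C)c1 | intermediate
4 | 3-methoxy-5-(methoxymethoxy)phenyl N-[tert-butyl(dimethyl)silyl]-N-(propan-2-yl)carbamate | COCOc1cc(OC)cc(OC(=O)N(C(C)C)[Si](C)(C)C(C)(C)C)c1 | intermediate
5 | 5-methoxy-3-(methoxymethoxy)-2-(trimethylsilyl)phenyl N-[tert-butyl(dimethyl)silyl]-N-(propan-2-yl)carbamate | COCOc1cc(OC)cc(OC(=O)N(C(C)C)[Si](C)(C)C(C)(C)C)c1[Si](C)(C)C | intermediate
6 | 5-methoxy-3-(methoxymethoxy)-2-(trimethylsilyl)phenyl N-(propan-2-yl)carbamate | COCOc1cc(OC)cc(OC(=O)NC(C)C)c1[Si](C)(C)C | intermediate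
7 | 5-methoxy-3-(methoxymethoxy)-2-(trimethylsilyl)phenol | COCOc1cc(OC)cc(O)c1[Si](C)(C)C | intermediate
8 | 5-methoxy-3-(methoxymethoxy)-2-(trimethylsilyl)phenyl trifluoromethanesulfonate | COCOc1cc(OC)cc(OS(=O)(=O)C(F)(F)F)c1[Si](C)(C)C | intermediate
9 | 3,5-dihydroxy-4-methoxybenzoic acid | COc1c(O)cc(C(=O)O)cc1O | starting material
10 | benzyl 3,5-bis(benzyloxy)-4-methoxybenzoate | COc1c(OCc2ccccc2)cc(C(=O)OCc2ccccc2)cc1OCc1ccccc1 | intermediate
11 | [3,5-bis(benzyloxy)-4-methoxyphenyl]methanol | COc1c(OCc2ccccc2)cc(CO)cc1OCc1ccccc1 | intermediate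
12 | 3,5-bis(benzyloxy)-4-methoxybenzaldehyde | COc1c(OCc2ccccc2)cc(C=O)cc1OCc1ccccc1 | intermediate
13 | 1,3-bis(benzyloxy)-5-(2,2-dibromoethenyl)-2-methoxybenzene | COc1c(OCc2ccccc2)cc(C=C(Br)Br)cc1OCc1ccccc1 | intermediate
14 | lithium [3,5-bis(benzyloxy)-4-methoxyphenyl]ethynide | [Li]C#Cc1cc(OCc2ccccc2)c(OC)c(OCc2ccccc2)c1 | intermediate
15 | 3-[3,5-bis(benzyloxy)-4-methoxyphenyl]prop-2-ynoic acid | OC(=O)C#Cc1cc(OCc2ccccc2)c(OC)c(OCc2ccccc2)c1 | intermediate
16 | 5-methoxy-3-(methoxymethoxy)benzyne (1,2-didehydro-5-methoxy-3-(methoxymethoxy)benzene) | COCOC1=CC(OC)=CC#C1 | intermediate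
17 | 3-[3,5-bis(benzyloxy)-4-methoxyphenyl]-1-[2-hydroxy-4-methoxy-6-(methoxymethoxy)phenyl]prop-2-yn-1-one | COCOc1cc(OC)cc(O)c1C(=O)C#Cc1cc(OCc2ccccc2)c(OC)c(OCc2ccccc2)c1 | intermediate
18 | 2-[3,5-bis(benzyloxy)-4-methoxyphenyl]-7-methoxy-5-(methoxymethoxy)-4H-chromen-4-one | COCOc1cc(OC)cc2oc(-c3cc(OCc4ccccc4)c(OC)c(OCc4ccccc4)c3)cc(=O)c12 | intermediate
19 | 1a-[3,5-bis(benzyloxy)-4-methoxyphenyl]-4-methoxy-6-(methoxymethoxy)-1a,7a-dihydro-7H-oxireno[2,3-b]chromen-7-one (2,3-epoxide of 18; racemic, cis-fused, one enantiomer drawn) | COc1c(OCc2ccccc2)cc(cc1OCc3ccccc3)[C@]45Oc6cc(OC)cc(OCOC)c6C(=O)[C@H]4O5 | intermediate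
20 | 2-[3,5-bis(benzyloxy)-4-methoxyphenyl]-3-hydroxy-7-methoxy-5-(methoxymethoxy)-4H-chromen-4-one | COCOc1cc(OC)cc2oc(-c3cc(OCc4ccccc4)c(OC)c(OCc4ccccc4)c3)c(O)c(=O)c12 | intermediate
21 | 2-[3,5-bis(benzyloxy)-4-methoxyphenyl]-3,5-dihydroxy-7-methoxy-4H-chromen-4-one | COc1cc(O)c2c(=O)c(O)c(-c3cc(OCc4ccccc4)c(OC)c(OCc4ccccc4)c3)oc2c1 | intermediate
22 | 3-(benzyloxy)-2-[3,5-bis(benzyloxy)-4-methoxyphenyl]-5-hydroxy-7-methoxy-4H-chromen-4-one | COc1cc(O)c2c(=O)c(OCc3ccccc3)c(-c3cc(OCc4ccccc4)c(OC)c(OCc4ccccc4)c3)oc2c1 | intermediate
23 | potassium 3-(benzyloxy)-2-[3,5-bis(benzyloxy)-4-methoxyphenyl]-5-hydroxy-7-methoxy-4-oxo-4H-chromen-8-yl sulfate | COc1cc(O)c2c(=O)c(OCc3ccccc3)c(-c3cc(OCc4ccccc4)c(OC)c(OCc4ccccc4)c3)oc2c1OS(=O)(=O)[O-].[K+] | intermediate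
24 | 3-(benzyloxy)-2-[3,5-bis(benzyloxy)-4-methoxyphenyl]-5,8-dihydroxy-7-methoxy-4H-chromen-4-one | COc1cc(O)c2c(=O)c(OCc3ccccc3)c(-c3cc(OCc4ccccc4)c(OC)c(OCc4ccccc4)c3)oc2c1O | intermediate
25 | 3-(benzyloxy)-2-[3,5-bis(benzyloxy)-4-methoxyphenyl]-5-hydroxy-7,8-dimethoxy-4H-chromen-4-one | COc1cc(O)c2c(=O)c(OCc3ccccc3)c(-c3cc(OCc4ccccc4)c(OC)c(OCc4ccccc4)c3)oc2c1OC | intermediate
26 | 2-(3,5-dihydroxy-4-methoxyphenyl)-3,5-dihydroxy-7,8-dimethoxy-4H-chromen-4-one | COc1cc(O)c2c(=O)c(O)c(-c3cc(O)c(OC)c(O)c3)oc2c1OC | target

## Step count and least certain steps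

Total: 15 steps. Longest linear sequence: 11 steps (steps 5 to 15, from 9). The ring A branch (steps 1 to 4) joins at step 10.

**Step 10 (key step).** The most likely failure is protonation of the aryl anion before acyl transfer, which stops at the aryl propiolate ester. Thermal decarboxylation of the caesium propiolate and competing 5-exo closure to the aurone are the other two risks. The fallback sets out from 3 and 13 and comes back at 18. Carbamate 3 is lithiated as in step 3 but quenched with iodine to give 2-iodo-5-methoxy-3-(methoxymethoxy)phenyl N-(propan-2-yl)carbamate F1, and Et2NH with DBU then frees 2-iodo-5-methoxy-3-(methoxymethoxy)phenol F2. Dibromoalkene 13 is treated with n-BuLi and quenched with water to give 1,3-bis(benzyloxy)-5-ethynyl-2-methoxybenzene F3. Carbonylative coupling of F2 and F3 (PdCl2(PPh3)2, CO, Et2NH, heat) forms the ynone, the amine adds to it, and the phenol displaces the amine in the 6-endo sense to give 18. This is the known carbonylative annulation of ortho-iodophenols with terminal alkynes to flavones.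

**Step 13.** Incomplete conversion is normal for the Elbs oxidation, and the lipophilic tribenzyl substrate may dissolve poorly in the alkaline medium. Partial loss of the 3-O-benzyl group during the acid hydrolysis of the sulfate is possible, and the quinol of the next step can oxidise in air. The fallback sets out from 22 and comes back at 26, and it avoids the free quinol of step 14 altogether. The 5-OH of 22 is benzylated under forcing conditions (BnBr, K2CO3, DMF, 80 °C) to 3,5-bis(benzyloxy)-2-[3,5-bis(benzyloxy)-4-methoxyphenyl]-7-methoxy-4H-chromen-4-one F4. Electrophilic iodination (N-iodosuccinimide, cat. CF3CO2H) at C8, the position favoured in 5-O-alkylated 5,7-dioxygenated flavones, gives 3,5-bis(benzyloxy)-2-[3,5-bis(benzyloxy)-4-methoxyphenyl]-8-iodo-7-methoxy-4H-chromen-4-one F5. Copper-mediated methoxylation (CuI, NaOMe, MeOH/DMF, heat) gives 3,5-bis(benzyloxy)-2-[3,5-bis(benzyloxy)-4-methoxyphenyl]-7,8-dimethoxy-4H-chromen-4-one F6, and hydrogenolysis of its four benzyl ethers (H2, Pd/C) gives 26.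

**Step 11.** Epoxidation of the electron-poor enone double bond may be slow, and prolonged exposure to the dioxirane invites oxidation of benzylic and acetal C–H bonds. The fallback sets out from 18 and comes back at 20. C3–H is deprotonated with LDA in THF at −78 °C and the anion trapped with B(OMe)3 to give dimethyl {2-[3,5-bis(benzyloxy)-4-methoxyphenyl]-7-methoxy-5-(methoxymethoxy)-4-oxo-4H-chromen-3-yl}boronate F7, which is oxidised in the same flask with H2O2 and acetic acid to 20. Compound 20 is then taken on with HCl in methanol as in step 11.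

**Step 3.** Lithiation may be incompletely selective between the position flanked by carbamate and OMOM and the one flanked by carbamate and OMe, and attack of n-BuLi on the carbamate is a lesser risk. The fallback sets out from 1 and comes back at 6, using symmetry for the lithiation and differentiating the oxygens afterwards. Compound 1 is converted with two equivalents of iPrNCO into 5-methoxy-1,3-phenylene bis[N-(propan-2-yl)carbamate] F8. Double N-silylation, lithiation at the only position flanked by two carbamates and quenching with TMSCl give 5-methoxy-2-(trimethylsilyl)-1,3-phenylene bis[N-(propan-2-yl)carbamate] F9. One carbamate is cleaved with one equivalent of Et2NH and DBU, the phenoxide formed slowing the second cleavage, to give 3-hydroxy-5-methoxy-2-(trimethylsilyl)phenyl N-(propan-2-yl)carbamate F10. MOMCl with iPr2NEt then gives 6.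

## Further compounds

F1 | step 10 | 2-iodo-5-methoxy-3-(methoxymethoxy)phenyl N-(propan-2-yl)carbamate | COCOc1cc(OC)cc(OC(=O)NC(C)C)c1I
F2 | step 10 | 2-iodo-5-methoxy-3-(methoxymethoxy)phenol | COCOc1cc(OC)cc(O)c1I
F3 | step 10 | 1,3-bis(benzyloxy)-5-ethynyl-2-methoxybenzene | C#Cc1cc(OCc2ccccc2)c(OC)c(OCc2ccccc2)c1
F4 | step 13 | 3,5-bis(benzyloxy)-2-[3,5-bis(benzyloxy)-4-methoxyphenyl]-7-methoxy-4H-chromen-4-one | COc1cc(OCc2ccccc2)c2c(=O)c(OCc3ccccc3)c(-c3cc(OCc4ccccc4)c(OC)c(OCc4ccccc4)c3)oc2c1
F5 | step 13 | 3,5-bis(benzyloxy)-2-[3,5-bis(benzyloxy)-4-methoxyphenyl]-8-iodo-7-methoxy-4H-chromen-4-one | COc1cc(OCc2ccccc2)c2c(=O)c(OCc3ccccc3)c(-c3cc(OCc4ccccc4)c(OC)c(OCc4ccccc4)c3)oc2c1I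
F6 | step 13 | 3,5-bis(benzyloxy)-2-[3,5-bis(benzyloxy)-4-methoxyphenyl]-7,8-dimethoxy-4H-chromen-4-one | COc1cc(OCc2ccccc2)c2c(=O)c(OCc3ccccc3)c(-c3cc(OCc4ccccc4)c(OC)c(OCc4ccccc4)c3)oc2c1OC
F7 | step 11 | dimethyl {2-[3,5-bis(benzyloxy)-4-methoxyphenyl]-7-methoxy-5-(methoxymethoxy)-4-oxo-4H-chromen-3-yl}boronate | COCOc1cc(OC)cc2oc(-c3cc(OCc4ccccc4)c(OC)c(OCc4ccccc4)c3)c(B(OC)OC)c(=O)c12
F8 | step 3 | 5-methoxy-1,3-phenylene bis[N-(propan-2-yl)carbamate] | COc1cc(OC(=O)NC(C)C)cc(OC(=O)NC(C)C)c1
F9 | step 3 | 5-methoxy-2-(trimethylsilyl)-1,3-phenylene bis[N-(propan-2-yl)carbamate] | COc1cc(OC(=O)NC(C)C)c([Si](C)(C)C)c(OC(=O)NC(C)C)c1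
F10 | step 3 | 3-hydroxy-5-methoxy-2-(trimethylsilyl)phenyl N-(propan-2-yl)carbamate | COc1cc(O)c([Si](C)(C)C)c(OC(=O)NC(C)C)c1
A1 | alternative 1 | 3,5-bis(benzyloxy)-N-hydroxy-4-methoxybenzenecarboximidoyl chloride | COc1c(OCc2ccccc2)cc(C(Cl)=NO)cc1OCc1ccccc1
A2 | alternative 1 | 2-{[2-(benzyloxy)-3,4,6-trimethoxyphenyl]ethynyl}-4,4,5,5-tetramethyl-1,3,2-dioxaborolane | COc1cc(OC)c(C#CB2OC(C)(C)C(C)(C)O2)c(OCc2ccccc2)c1OC
A3 | alternative 1 | 5-[2-(benzyloxy)-3,4,6-trimethoxyphenyl]-3-[3,5-bis(benzyloxy)-4-methoxyphenyl]-4-(4,4,5,5-tetramethyl-1,3,2-dioxaborolan-2-yl)isoxazole | COc1cc(OC)c(-c2onc(-c3cc(OCc4ccccc4)c(OC)c(OCc4ccccc4)c3)c2B2OC(C)(C)C(C)(C)O2)c(OCc2ccccc2)c1OC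
A4 | alternative 2 | 2-(benzyloxy)-1-[3,5-bis(benzyloxy)-4-methoxyphenyl]-3-(2-hydroxy-4,5-dimethoxyphenyl)propane-1,3-dione | COc1cc(O)c(cc1OC)C(=O)C(OCc2ccccc2)C(=O)c3cc(OCc4ccccc4)c(OC)c(OCc5ccccc5)c3
A5 | alternative 2 | 2-(benzyloxy)-1-[3,5-bis(benzyloxy)-4-methoxyphenyl]-3-(3,3,4-trimethoxy-6-oxocyclohexa-1,4-dien-1-yl)propane-1,3-dione | COC1=CC(=O)C(=CC1(OC)OC)C(=O)C(OCc1ccccc1)C(=O)c1cc(OCc2ccccc2)c(OC)c(OCc2ccccc2)c1
A6 | alternative 2 | 3-(benzyloxy)-2-[3,5-bis(benzyloxy)-4-methoxyphenyl]-5-hydroxy-7,8-dimethoxy-4H-chromen-4-one | COc1cc(O)c2c(=O)c(OCc3ccccc3)c(-c3cc(OCc4ccccc4)c(OC)c(OCc4ccccc4)c3)oc2c1OC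
A7 | alternative 3 | methyl 2-(6-{2-[3,5-bis(benzyloxy)-4-methoxyphenyl]-2-oxoethyl}-4-oxo-4H-pyran-2-yl)acetate | COC(=O)Cc1cc(=O)cc(CC(=O)c2cc(OCc3ccccc3)c(OC)c(OCc3ccccc3)c2)o1
A8 | alternative 3 | methyl 9-[3,5-bis(benzyloxy)-4-methoxyphenyl]-3,5,7,9-tetraoxononanoate | COC(=O)CC(=O)CC(=O)CC(=O)CC(=O)c1cc(OCc2ccccc2)c(OC)c(OCc2ccccc2)c1
A9 | alternative 3 | 2-[3,5-bis(benzyloxy)-4-methoxyphenyl]-5,7-dihydroxy-4H-chromen-4-one | Oc1cc(O)c2c(=O)cc(-c3cc(OCc4ccccc4)c(OC)c(OCc4ccccc4)c3)oc2c1
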